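**Strategy.** Ring B is closed last, across its C10–C11 bond. The key step exploits the 1,4-relationship in ring B between the C8 oxygen and the methyl-bearing C11: C8(O)–C9–C10 is read as a vinyl ketone, and C11 with its methyl as the secondary radical of a vinyl group on C12. One iron-mediated hydrogen-atom-transfer Giese cyclization joins C10 to C11, sets the C11 stereocentre and leaves a C8 ketone from which both ring B oxygens are installed. The precursor, a ring A cyclohexene bearing trans acryloyl and vinyl groups, comes from an ester-tethered intramolecular Diels–Alder reaction fixing C4, C7, C12 and quaternary C13; the C14–C16 hydroxy ketone travels as an isoxazoline.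

Key step: step 13

Remarks
- Numbering used throughout: sec-butyl = C1–C2–C3(C19); ring A = C4, C5=C6, C7, C12, C13; ring B = C7, C8(OH), C9(O-acyl), C10, C11(C17 methyl), C12; C13 carries the C18 methyl and the chain C14(=O)–C15–C16–OH. β is the face of H-7 and of the C13 methyl; α is the face of H-12, of the sec-butyl group and of C14. Isoxazolin-3-yl = 4,5-dihydro-1,2-oxazol-3-yl.
- Assumption: (R)-2-methylbutan-1-ol, triethyl 4-phosphonocrotonate, ethyl (2E)-3-methyl-4-oxobut-2-enoate and 3-methylglutaconic acid (E/Z mixture) are taken as commercial.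

Step 1
Reactants: 1 (R)-2-methylbutan-1-ol; 2 triethyl 4-phosphonocrotonate
Product: 4 ethyl (2E,4E,6R)-6-methylocta-2,4-dienoate, via (R)-2-methylbutanal 3 (not isolated)
Conditions: NaOCl, TEMPO (cat.), KBr (cat.), CH2Cl2/aq. NaHCO3, 0 °C; dried CH2Cl2 solution of 3 added to 2, LiHMDS, THF, −78 → 0 °C
Reagents that add atoms: none
Why: The Anelli oxidation should give the α-chiral aldehyde without epimerization and the vinylogous Horner–Wadsworth–Emmons olefination builds the (E,E)-dienoate, so the C3 stereocentre comes unchanged from the starting alcohol.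

Step 2
Reactants: 4 ethyl (2E,4E,6R)-6-methylocta-2,4-dienoate
Product: 5 (2E,4E,6R)-6-methylocta-2,4-dien-1-ol
Conditions: i-Bu2AlH (DIBAL-H), CH2Cl2, −78 °C
Reagents that add atoms: none
Why: Hydride 1,2-reduction of the ester to the allylic alcohol leaves the conjugated diene untouched.

Step 3
Reactants: 5 (2E,4E,6R)-6-methylocta-2,4-dien-1-ol
Product: 6 (2E,4E,6R)-6-methylocta-2,4-dienal
Conditions: MnO2, CH2Cl2, 23 °C
Reagents that add atoms: none
Why: MnO2 oxidises the dienylic alcohol selectively to the aldehyde (allylic oxidation) without touching the remote stereocentre.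

Step 4
Reactants: 6 (2E,4E,6R)-6-methylocta-2,4-dienal
Product: 7 (3S,4E,6E,8R)-8-methyldeca-1,4,6-trien-3-ol
Conditions: (CH2=CH)2Zn, (−)-MIB [(2S)-3-exo-morpholinoisoborneol] (10 mol %), toluene, −20 °C
Reagents that add atoms: divinylzinc, C=C[Zn]C=C
Why: Amino-alcohol-catalysed asymmetric vinylzinc addition should set the carbinol centre (future C8) as (S) under reagent control, (−)-MIB delivering the vinyl group to the face it uses in dialkylzinc additions that give (S)-alcohols.

Step 5
Reactants: 8 ethyl (2E)-3-methyl-4-oxobut-2-enoate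
Product: 9 ethyl (2E,4E)-4-(hydroxyimino)-3-methylbut-2-enoate
Conditions: NH2OH·HCl, NaOAc, EtOH/H2O, 23 °C
Reagents that add atoms: hydroxylamine hydrochloride, [NH3+]O.[Cl-]
Why: Oxime formation on the aldehyde provides the precursor of the nitrile oxide.

Step 6
Reactants: 9 ethyl (2E,4E)-4-(hydroxyimino)-3-methylbut-2-enoate
Product: 12 ethyl (2E)-3-(4,5-dihydro-1,2-oxazol-3-yl)but-2-enoate, via hydroximoyl chloride 10 (not isolated), via nitrile oxide 11 (not isolated)
Conditions: N-chlorosuccinimide, DMF, 23 °C; then ethene (5 bar), Et3N (slow addition), CH2Cl2, 0 → 23 °C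
Reagents that add atoms: ethene, C=C
Why: Chlorination and dehydrochlorination of the aldoxime generate a nitrile oxide that undergoes 1,3-dipolar cycloaddition with ethene, giving the isoxazoline as a latent C14–C16 β-hydroxy ketone that should resist the later base and hydride steps.

Step 7
Reactants: 12 ethyl (2E)-3-(4,5-dihydro-1,2-oxazol-3-yl)but-2-enoate
Product: 13 (2E)-3-(4,5-dihydro-1,2-oxazol-3-yl)but-2-enoic acid
Conditions: LiOH, THF/H2O, 0 → 23 °C; then dilute HCl
Reagents that add atoms: lithium hydroxide, [Li+].[OH-]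
Why: Saponification frees the acid for the tether without affecting the E-alkene or the isoxazoline.

Step 8
Reactants: 7 (3S,4E,6E,8R)-8-methyldeca-1,4,6-trien-3-ol; 13 (2E)-3-(4,5-dihydro-1,2-oxazol-3-yl)but-2-enoic acid
Product: 14 (3S,4E,6E,8R)-8-methyldeca-1,4,6-trien-3-yl (2E)-3-(4,5-dihydro-1,2-oxazol-3-yl)but-2-enoate
Conditions: DCC, DMAP (cat.), CH2Cl2, 0 → 23 °C
Reagents that add atoms: none
Why: Steglich esterification joins diene and dienophile through the C8–O–C11(=O) tether under neutral conditions that spare the acid-sensitive bis-allylic alcohol.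

Step 9
Reactants: 14 (3S,4E,6E,8R)-8-methyldeca-1,4,6-trien-3-yl (2E)-3-(4,5-dihydro-1,2-oxazol-3-yl)but-2-enoate
Product: 15 trans-fused lactone of ring A (4α-sec-butyl; 13β-methyl; 13α-isoxazolin-3-yl; lactone C7–C8–O–C11(=O)–C12 with the C8 vinyl group cis to H-7)
Conditions: toluene (high dilution), BHT (cat.), 110 °C
Reagents that add atoms: none
Why: In this ester-tethered intramolecular Diels–Alder reaction, suprafacial addition of the (E,E)-diene and (E)-dienophile makes the sec-butyl group and C8 cis and C11 and C14 trans, the tether-exo/isoxazoline-endo transition state should give the trans-fused lactone with C14 cis to the sec-butyl group, and the C8 stereocentre (H-8 eclipsing the diene, vinyl turned away from C6) selects the diene face, so C4, C7, C12 and C13 are set together.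

Step 10
Reactants: 15 trans-fused lactone of ring A
Product: 16 lactol of 15 (C11 hemiacetal; anomeric mixture)
Conditions: i-Bu2AlH (DIBAL-H), CH2Cl2, −78 °C
Reagents that add atoms: none
Why: Partial reduction of the lactone stops at the lactol at low temperature and is expected to spare the isoxazoline C=N bond.

Step 11
Reactants: 16 lactol of 15
Product: 18 ring A dienol (7α-(1-hydroxyprop-2-en-1-yl); 12β-vinyl), via hydroxy aldehyde 17 (not isolated)
Conditions: Ph3PCH3Br, KOtBu, THF, 0 → 23 °C
Reagents that add atoms: methyltriphenylphosphonium bromide, C[P+](c1ccccc1)(c1ccccc1)c1ccccc1.[Br-]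
Why: Wittig methylenation of the ring-opened hydroxy aldehyde turns C11 into the vinyl group whose terminal carbon becomes the C11 methyl, and C12 (α to the aldehyde) already sits in the thermodynamically preferred trans arrangement to the C7 substituent.

Step 12
Reactants: 18 ring A dienol
Product: 19 ring A dienone (7α-acryloyl; 12β-vinyl)
Conditions: Dess–Martin periodinane, CH2Cl2, 0 → 23 °C
Reagents that add atoms: none
Why: Dess–Martin oxidation of the allylic C8 alcohol gives the vinyl ketone and erases the C8 stereocentre after it has done its work in step 9.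

Step 13
Reactants: 19 ring A dienone
Product: 20 trans-decalin-8-one (ring B closed; 11α-methyl equatorial; H-7β; H-12α)
Conditions: Fe(acac)3 (30 mol %), PhSiH3, EtOH/ethylene glycol, 60 °C
Reagents that add atoms: none
Why: An iron hydride formed from Fe(acac)3 and PhSiH3 transfers a hydrogen atom to the terminal carbon of the C12 vinyl group, giving the secondary C11 radical that already carries the future methyl; this nucleophilic radical adds to C10, the terminus of the C8 vinyl ketone, and the resulting C9 α-keto radical is reduced and protonated. The closest known reaction type is the iron-mediated MHAT reductive olefin coupling (radical Giese addition) in its intramolecular form. Ring B closes in the 6-endo-trig mode, the 5-exo alternative being disfavoured because it would attack the α-carbon of the enone. C11 is set in a chair-like transition state built on the trans C7/C12 substituents, where the methyl takes the equatorial position because an axial methyl would be syn-axial to the axial C13 methyl. The step needs hydrogen-atom transfer to the monosubstituted vinyl group rather than to the cis-disubstituted C5=C6 alkene (much slower in MHAT) or the enone, and fast intramolecular capture by the electrophilic vinyl ketone secures the pathway.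

Step 14
Reactants: 20 trans-decalin-8-one
Product: 22 9β-hydroxy-trans-decalin-8-one (axial alcohol), via potassium enolate 21 (not isolated)
Conditions: KHMDS, THF, −78 °C; then 3-phenyl-2-(phenylsulfonyl)oxaziridine, −78 °C; aq. NH4Cl
Reagents that add atoms: 3-phenyl-2-(phenylsulfonyl)oxaziridine, O=S(=O)(N1OC1c1ccccc1)c1ccccc1
Why: Kinetic deprotonation should occur at the C9 methylene (C7–H is tertiary and screened by the axial C13 methyl), and Davis enolate hydroxylation along the axial β trajectory, which meets only the axial hydrogens at C7 and C11, should give the axial 9β-alcohol.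

Step 15
Reactants: 23 3-methylglutaconic acid (E/Z mixture)
Product: 24 3-methylglutaconic anhydride (4-methyl-2H-pyran-2,6(3H)-dione)
Conditions: Ac2O, reflux
Reagents that add atoms: none
Why: Dehydrative cyclisation gives the cyclic anhydride, on which both alkene isomers converge and in which the two carboxyl carbons are held cis.

Step 16
Reactants: 22 9β-hydroxy-trans-decalin-8-one; 24 3-methylglutaconic anhydride
Product: 25 9β-[(3Z)-4-carboxy-3-methylbut-3-enoyl]oxy-trans-decalin-8-one
Conditions: 24 (excess), toluene, 70 °C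
Reagents that add atoms: none
Why: The C9 alcohol opens the cyclic anhydride at its non-conjugated carbonyl (acyl transfer without base, which would only deprotonate the anhydride), giving the half ester whose free enoic acid keeps the Z geometry of the ring.

Step 17
Reactants: 25 9β-acyloxy-trans-decalin-8-one
Product: 26 8β-hydroxy-9β-acyloxy decalin (isoxazoline still in place)
Conditions: NaBH4, CeCl3·7H2O, MeOH, −78 °C
Reagents that add atoms: none
Why: Luche-type reduction delivers hydride axially from the α face, anti to the axial C9 acyloxy group, giving the equatorial 8β-alcohol cis to the ester, while low temperature and the cerium salt should suppress acyl migration.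

Step 18
Reactants: 26 8β-hydroxy-9β-acyloxy decalin
Product: 28 tandyukisin D, via β-hydroxy imine 27 (not isolated)
Conditions: Mo(CO)6, MeCN/H2O, 80 °C
Reagents that add atoms: water, O
Why: Mo(CO)6 cleaves the isoxazoline N–O bond reductively and the β-hydroxy imine hydrolyses in the aqueous medium, unveiling the C14 ketone and C16 alcohol under neutral conditions that tolerate the alkenes, the ester and the acid.

**Compound list**

1 | (R)-2-methylbutan-1-ol | CC[C@@H](C)CO | starting material
2 | triethyl 4-phosphonocrotonate | CCOC(=O)/C=C/CP(=O)(OCC)OCC | starting material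
3 | (R)-2-methylbutanal | CC[C@@H](C)C=O | intermediate
4 | ethyl (2E,4E,6R)-6-methylocta-2,4-dienoate | CC[C@@H](C)/C=C/C=C/C(=O)OCC | intermediate
5 | (2E,4E,6R)-6-methylocta-2,4-dien-1-ol | CC[C@@H](C)/C=C/C=C/CO | intermediate
6 | (2E,4E,6R)-6-methylocta-2,4-dienal | CC[C@@H](C)/C=C/C=C/C=O | intermediate
7 | (3S,4E,6E,8R)-8-methyldeca-1,4,6-trien-3-ol | CC[C@@H](C)/C=C/C=C/[C@H](C=C)O | intermediate
8 | ethyl (2E)-3-methyl-4-oxobut-2-enoate | CCOC(=O)/C=C(/C=O)C | starting material
9 | ethyl (2E,4E)-4-(hydroxyimino)-3-methylbut-2-enoate | CCOC(=O)/C=C(/C=N/O)C | intermediate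
10 | hydroximoyl chloride of 9 (C=N geometry not defined) | CCOC(=O)/C=C(/C(Cl)=NO)C | intermediate
11 | nitrile oxide from 10 | CCOC(=O)/C=C(/C#[N+][O-])C | intermediate
12 | ethyl (2E)-3-(4,5-dihydro-1,2-oxazol-3-yl)but-2-enoate | CCOC(=O)/C=C(/C1=NOCC1)C | intermediate
13 | (2E)-3-(4,5-dihydro-1,2-oxazol-3-yl)but-2-enoic acid | OC(=O)/C=C(/C1=NOCC1)C | intermediate
14 | (3S,4E,6E,8R)-8-methyldeca-1,4,6-trien-3-yl (2E)-3-(4,5-dihydro-1,2-oxazol-3-yl)but-2-enoate | CC[C@@H](C)/C=C/C=C/[C@H](C=C)OC(=O)/C=C(/C1=NOCC1)C | intermediate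
15 | trans-fused lactone of ring A (4α-sec-butyl, H-7β, H-12α, 13β-methyl, 13α-isoxazolin-3-yl; lactone C7–C8–O–C11(=O)–C12, C8 vinyl cis to H-7) | CC[C@@H](C)[C@H]1C=C[C@H]2[C@H](C=C)OC(=O)[C@@H]2[C@@]1(C)C3=NOCC3 | intermediate
16 | lactol of 15 (C11 hemiacetal, anomeric mixture) | CC[C@@H](C)[C@H]1C=C[C@H]2[C@H](C=C)OC(O)[C@@H]2[C@@]1(C)C3=NOCC3 | intermediate
17 | open hydroxy aldehyde of 16 (7α-(1-hydroxyprop-2-en-1-yl), 12β-formyl) | CC[C@@H](C)[C@H]1C=C[C@@H]([C@@H](O)C=C)[C@H](C=O)[C@@]1(C)C2=NOCC2 | intermediate
18 | ring A dienol (7α-(1-hydroxyprop-2-en-1-yl), 12β-vinyl) | CC[C@@H](C)[C@H]1C=C[C@@H]([C@@H](O)C=C)[C@H](C=C)[C@@]1(C)C2=NOCC2 | intermediate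
19 | ring A dienone (7α-acryloyl, 12β-vinyl) | CC[C@@H](C)[C@H]1C=C[C@@H](C(=O)C=C)[C@H](C=C)[C@@]1(C)C2=NOCC2 | intermediate
20 | trans-decalin-8-one (11α-methyl, H-7β, H-12α, 13α-isoxazolin-3-yl) | CC[C@@H](C)[C@H]1C=C[C@H]2C(=O)CC[C@@H](C)[C@@H]2[C@@]1(C)C3=NOCC3 | intermediate
21 | potassium C8–C9 enolate of 20 | CC[C@@H](C)[C@H]1C=C[C@H]2C([O-])=CC[C@@H](C)[C@@H]2[C@@]1(C)C3=NOCC3.[K+] | intermediate
22 | 9β-hydroxy-trans-decalin-8-one (axial OH) | CC[C@@H](C)[C@H]1C=C[C@H]2C(=O)[C@H](O)C[C@@H](C)[C@@H]2[C@@]1(C)C3=NOCC3 | intermediate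
23 | 3-methylglutaconic acid (E/Z mixture) | CC(=CC(=O)O)CC(=O)O | starting material
24 | 3-methylglutaconic anhydride | CC1=CC(=O)OC(=O)C1 | intermediate
25 | 9β-[(3Z)-4-carboxy-3-methylbut-3-enoyl]oxy-trans-decalin-8-one | CC[C@@H](C)[C@H]1C=C[C@H]2C(=O)[C@H](OC(=O)C/C(C)=C\C(=O)O)C[C@@H](C)[C@@H]2[C@@]1(C)C3=NOCC3 | intermediate
26 | 8β-hydroxy-9β-acyloxy decalin with isoxazoline | CC[C@@H](C)[C@H]1C=C[C@H]2[C@H](O)[C@H](OC(=O)C/C(C)=C\C(=O)O)C[C@@H](C)[C@@H]2[C@@]1(C)C3=NOCC3 | intermediate
27 | C14 β-hydroxy imine | CC[C@@H](C)[C@H]1C=C[C@H]2[C@H](O)[C@H](OC(=O)C/C(C)=C\C(=O)O)C[C@@H](C)[C@@H]2[C@@]1(C)C(=N)CCO | intermediate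
28 | tandyukisin D | CC[C@@H](C)[C@H]1C=C[C@H]2[C@H](O)[C@H](OC(=O)C/C(C)=C\C(=O)O)C[C@@H](C)[C@@H]2[C@@]1(C)C(=O)CCO | target

**Step count.** Total: 18 steps. Longest linear sequence: 14 steps (steps 1–4, 8–14, 16–18).

**Steps most likely to fail**

Step 13. Hydrogen-atom transfer to the monosubstituted C12 vinyl group may be slower than direct reduction of the vinyl ketone, so saturation of the enone could outrun ring closure. The fallback generates the same C11 radical by C–O homolysis instead of MHAT. It sets out from lactol 16: MeMgBr adds to the open aldehyde form to give the C11 methyl carbinol diol F1 (epimers at C11 are inconsequential). MnO2 then oxidises only the allylic C8 alcohol to the hydroxy vinyl ketone F2, and 1,1'-thiocarbonyldiimidazole converts the C11 alcohol into the imidazole-1-carbothioate F3. Bu3SnH/AIBN (benzene, 80 °C, slow addition) gives the secondary C11 radical by Barton–McCombie fragmentation, which closes ring B by the same 6-endo addition and returns to the route at 20.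

Step 9. The tether-exo transition state may not be preferred enough, so the cis-fused lactone with the wrong C13 configuration could compete; facial control by C8 may also be incomplete.

Step 14. Oxygen transfer to the enolate may occur from the α face, giving the equatorial 9α-alcohol instead of the axial one. The fallback makes the equatorial epimer on purpose and inverts it. It sets out from 20: hydroxylation as in step 14 followed by Et3N/MeOH equilibration of the ketol should give the hydrogen-bonded equatorial 9α-hydroxy ketone F4. Mitsunobu reaction (PPh3, DIAD, chloroacetic acid) inverts C9 to the axial 9β-chloroacetate F5, and thiourea removes the chloroacetyl group, returning to the route at 22.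

Further compounds
F1 | step 13 | ring A diol: 7α-(1-hydroxyprop-2-en-1-yl), 12β-(1-hydroxyethyl) (C11 epimers) | CC[C@@H](C)[C@H]1C=C[C@@H]([C@@H](O)C=C)[C@H](C(C)O)[C@@]1(C)C2=NOCC2
F2 | step 13 | hydroxy vinyl ketone: 7α-acryloyl, 12β-(1-hydroxyethyl) | CC[C@@H](C)[C@H]1C=C[C@@H](C(=O)C=C)[C@H](C(C)O)[C@@]1(C)C2=NOCC2
F3 | step 13 | O-alkyl 1H-imidazole-1-carbothioate of F2 | CC[C@@H](C)[C@H]1C=C[C@@H](C(=O)C=C)[C@H](C(C)OC(=S)n2ccnc2)[C@@]1(C)C3=NOCC3
F4 | step 14 | 9α-hydroxy-trans-decalin-8-one (equatorial OH, C9 epimer of 22) | CC[C@@H](C)[C@H]1C=C[C@H]2C(=O)[C@@H](O)C[C@@H](C)[C@@H]2[C@@]1(C)C3=NOCC3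
F5 | step 14 | 9β-chloroacetoxy-trans-decalin-8-one | CC[C@@H](C)[C@H]1C=C[C@H]2C(=O)[C@H](OC(=O)CCl)C[C@@H](C)[C@@H]2[C@@]1(C)C3=NOCC3
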